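- Late in the dawn run L slows down, and the dusk run hardly moves, so I reckon with what is left above a floor and not with what is made.

common to all: E 2.5 mol%

| charge | L | J | remark | time |
|---|---|---|---|---|
| dusk | 0.025 M | 0.14 mM | run made earlier |  |
| dawn | 0.10 M | 0.14 mM | run made earlier |  |
| winter | 0.050 M | 0.28 mM | run made earlier |  |
| flask | 0.050 M | 0.14 mM |  | 12 min |

| run | time / min | Q / % | L / % |
|---|---|---|---|
| dusk | 1.33 | 1.7 | 97.4 |
| dusk | 3.00 | 0.6 | 99.8 |
| dusk | 6.00 | 3.5 | 96.2 |
| dusk | 10.0 | 4.3 | 94.9 |
| dawn | 1.33 | 20.6 | 81.2 |
| dawn | 3.00 | 41.7 | 59.5 |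
| dawn | 6.00 | 60.8 | 37.5 |
| dawn | 10.0 | 71.6 | 27.3 |
| winter | 1.33 | 7.1 | 94.0 |
| winter | 3.00 | 15.5 | 84.8 |
| winter | 6.00 | 29.1 | 73.0 |
| winter | 10.0 | 37.9 | 61.0 |

(readings scatter by 1 percentage point)

- average number of monomer units in a chain (chains begun, living or dead) at 12 min
- part of the L that has reacted at 12 min

- the average divides the monomer in chains by the number of chains begun, living and dead together
- the earlier runs were read with a standard deviation of 1 percentage point
- the earlier runs do not show the number of chains; that part of a forecast is a guess

- The dawn run sinks to 0.0273 M, and the dusk run still holds 0.0237 M at 10.0 min. I take this reading as the floor Lf, the equilibrium monomer level.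
- Two times matter: the asked time, and th, the time in which the excess of L over Lf halves.
- The winter run has the flask's charge of E, 1.25 mM, and its J differs by 0.140 mM, which is less than that charge, so I lend its th to the flask as an estimate.
- By the readings, the winter excess falls from 0.0263 M to 0.006775 M in 10.0 min, which reads as th = 5.11 min, the half-time of the excess.
- By this reckoning the flask passes 2.35 half-times and keeps 19.7% of its excess. My estimate of L is then 0.0289 M, and of c 42.2%.
- The readings do not show the chains, so dp stays a guess for me.
- The forecast, slightly above my c, gives c = 43% and dp = 18, holding that “propagation is reversible”.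
- The flask gives c = 42.7% and dp = 46.0.

    2 E → Z (k = 37.0 /M/s)
    L + E → X + Q (k = 0.450 /M/s)
    E + J → G (k = 7800 /M/s)
    L + X → Q + X, rate k4*[X]*[L] (k = 4.80 /M/s)
    Q + X → L + X, rate k5*[X] as long as [Q] is above zero (k = 0.110 /s)

- In the flask at 5.46 min, L has a half-life of 5.2 min by the making of Q, and Q is made 1.60 times as fast as it is used up, each step taken net. At 12.0 min that ratio is 1.25, with L at 57.3% of its charge, above my Lf at 47.5%. For the neighbour flask read at 20 min, my th leaves 6.65% of the excess, so I reckon L at 50.9%, and that flask holds 49.7%.

The runs were computed with constants of no real substance.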